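The route rests on cutting the bond between the benzylic CH2 and C3 of the butyrolactone ring. The key step joins the lithium enolate of a 4-substituted γ-butyrolactone, which already carries C4 and the exocyclic carbinol carbon in their final configurations, to a silyl-protected vanillyl bromide. In one operation it forms that C–C bond and sets C3. It exploits the acidity of C3–H next to the lactone carbonyl and the trans-1,2 relationship of the C3 and C4 substituents on the five-membered ring: the bulky C4 side chain blocks one enolate face. The lactone comes from a magnesium-catalysed anti-aldol of a succinate imide with silylated vanillin, which sets both other stereocentres at once.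

Key step: step 8

Remark: the structure is taken as drawn, (3R,4R) on the lactone ring (O1, C2 carbonyl, C3, C4, C5) and (R) at the benzylic carbinol carbon; TBS = tert-butyldimethylsilyl, TMS = trimethylsilyl.

Step 1
Reactants: 1 vanillin
Product: 2 4-[(tert-butyldimethylsilyl)oxy]-3-methoxybenzaldehyde
Conditions: TBSCl, imidazole, DMF, 0 °C to rt
Reagents that add atoms: tert-butyldimethylsilyl chloride, CC(C)(C)[Si](C)(C)Cl
Why: Imidazole-promoted O-silylation of the phenol leaves the aldehyde untouched and masks the only acidic hydrogen of the aryl unit for the later enolate chemistry.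

Step 2
Reactants: 2 4-[(tert-butyldimethylsilyl)oxy]-3-methoxybenzaldehyde
Product: 3 {4-[(tert-butyldimethylsilyl)oxy]-3-methoxyphenyl}methanol
Conditions: NaBH4, MeOH/THF, 0 °C
Reagents that add atoms: none
Why: Borohydride reduction of the aryl aldehyde to the benzylic alcohol is fast at 0 °C, where the aryl silyl ether should survive.

Step 3
Reactants: 3 {4-[(tert-butyldimethylsilyl)oxy]-3-methoxyphenyl}methanol
Product: 4 [4-(bromomethyl)-2-methoxyphenoxy](tert-butyl)dimethylsilane
Conditions: PBr3 (0.4 equiv), Et2O, 0 °C; used at once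
Reagents that add atoms: phosphorus tribromide, BrP(Br)Br
Why: The benzylic alcohol is activated as a phosphite ester and displaced by bromide (SN2); the electron-rich bromide is prone to ionisation and is therefore used without storage.

Step 4
Reactants: 5 (R)-4-benzyl-1,3-oxazolidin-2-one; 6 4-tert-butoxy-4-oxobutanoic acid
Product: 8 tert-butyl 4-[(4R)-4-benzyl-2-oxo-1,3-oxazolidin-3-yl]-4-oxobutanoate, via mixed pivalic anhydride 7 (not isolated)
Conditions: 6, t-BuCOCl, Et3N, THF, −20 °C; then LiCl, 5, −20 °C to rt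
Reagents that add atoms: none
Why: N-acylation of the oxazolidinone through a mixed anhydride, in which the hindered pivaloyl carbonyl directs attack to the succinyl carbonyl and the tert-butyl ester is inert.

Step 5
Reactants: 8 tert-butyl 4-[(4R)-4-benzyl-2-oxo-1,3-oxazolidin-3-yl]-4-oxobutanoate; 2 4-[(tert-butyldimethylsilyl)oxy]-3-methoxybenzaldehyde
Product: 10 tert-butyl (3S,4R)-3-[(4R)-4-benzyl-2-oxo-1,3-oxazolidine-3-carbonyl]-4-{4-[(tert-butyldimethylsilyl)oxy]-3-methoxyphenyl}-4-hydroxybutanoate, via trimethylsilyl ether 9 (not isolated)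
Conditions: MgCl2 (0.2 equiv), Et3N, TMSCl, EtOAc, 23 °C; then 1 M HCl, THF, 0 °C
Reagents that add atoms: none
Why: Magnesium halide-catalysed direct anti-aldol of an N-acyl oxazolidinone with a non-enolisable aryl aldehyde: soft enolisation gives the chelated (Z)-enolate, which should add through a boat-like transition state on the face remote from the auxiliary benzyl group (the face used in chelate-controlled alkylations) to set the (3S,4R) anti pair, while TMSCl silylates the aldolate to turn the catalyst over and block retro-aldol, and brief dilute acid removes only the TMS group.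

Step 6
Reactants: 10 tert-butyl (3S,4R)-3-[(4R)-4-benzyl-2-oxo-1,3-oxazolidine-3-carbonyl]-4-{4-[(tert-butyldimethylsilyl)oxy]-3-methoxyphenyl}-4-hydroxybutanoate
Product: 11 tert-butyl (3S,4R)-3-[(4R)-4-benzyl-2-oxo-1,3-oxazolidine-3-carbonyl]-4-[(tert-butyldimethylsilyl)oxy]-4-{4-[(tert-butyldimethylsilyl)oxy]-3-methoxyphenyl}butanoate
Conditions: TBSOTf, 2,6-lutidine, CH2Cl2, −78 to 0 °C
Reagents that add atoms: tert-butyldimethylsilyl trifluoromethanesulfonate, CC(C)(C)[Si](C)(C)OS(=O)(=O)C(F)(F)F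
Why: The silyl triflate silylates the hindered secondary benzylic alcohol under non-basic conditions that cause no retro-aldol, so this hydroxyl cannot later form the regioisomeric lactone.

Step 7
Reactants: 11 tert-butyl (3S,4R)-3-[(4R)-4-benzyl-2-oxo-1,3-oxazolidine-3-carbonyl]-4-[(tert-butyldimethylsilyl)oxy]-4-{4-[(tert-butyldimethylsilyl)oxy]-3-methoxyphenyl}butanoate
Product: 13 (4R)-4-[(R)-[(tert-butyldimethylsilyl)oxy]{4-[(tert-butyldimethylsilyl)oxy]-3-methoxyphenyl}methyl]oxolan-2-one, via hydroxy ester 12 (not isolated)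
Conditions: LiBH4, MeOH (1 equiv), THF, 0 °C; aqueous work-up; then (+)-camphor-10-sulfonic acid (0.1 equiv), PhMe, 60 °C
Reagents that add atoms: none
Why: LiBH4 reduces the activated exocyclic imide carbonyl to the primary alcohol while the tert-butyl ester survives, and acid-catalysed 5-exo-trig transesterification by that alcohol then closes the γ-lactone without touching either stereocentre.

Step 8
Reactants: 13 (4R)-4-[(R)-[(tert-butyldimethylsilyl)oxy]{4-[(tert-butyldimethylsilyl)oxy]-3-methoxyphenyl}methyl]oxolan-2-one; 4 [4-(bromomethyl)-2-methoxyphenoxy](tert-butyl)dimethylsilane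
Product: 15 (3R,4R)-3-({4-[(tert-butyldimethylsilyl)oxy]-3-methoxyphenyl}methyl)-4-[(R)-[(tert-butyldimethylsilyl)oxy]{4-[(tert-butyldimethylsilyl)oxy]-3-methoxyphenyl}methyl]oxolan-2-one, via lithium enolate 14 (not isolated)
Conditions: LiN(iPr)2 (1.05 equiv), THF, −78 °C; then 4, DMPU, −78 to −40 °C
Reagents that add atoms: none
Why: LiN(iPr)2 removes C3–H of lactone 13 to give lithium enolate 14, whose C3 displaces bromide from benzylic bromide 4 in an SN2 alkylation that forms the CH2–C3 bond. The closest known reaction type is the trans-selective benzylation of 4-substituted γ-butyrolactone enolates used for dibenzylbutyrolactone lignans. No ring is closed in this step. The new C3 stereocentre is controlled by the neighbouring C4 stereocentre: the bulky silyloxy(aryl)methyl group shields one face of the planar enolate, so the electrophile should enter anti to it and give the 3,4-trans (3R,4R) lactone. The step needs C- over O-alkylation, monoalkylation and no erosion at C4 or the carbinol carbon. These are secured by the soft benzylic bromide with DMPU at low temperature, by the hindered tertiary C3–H of the product, and by the absence of an acidic hydrogen or a beta leaving group at those centres (the silyl ether sits gamma to the enolate carbon).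

Step 9
Reactants: 15 (3R,4R)-3-({4-[(tert-butyldimethylsilyl)oxy]-3-methoxyphenyl}methyl)-4-[(R)-[(tert-butyldimethylsilyl)oxy]{4-[(tert-butyldimethylsilyl)oxy]-3-methoxyphenyl}methyl]oxolan-2-one
Product: 16 (3R,4R)-3-[(4-hydroxy-3-methoxyphenyl)methyl]-4-[(R)-hydroxy(4-hydroxy-3-methoxyphenyl)methyl]oxolan-2-one
Conditions: Bu4NF, AcOH (1:1, 4 equiv), THF, 0 °C to rt
Reagents that add atoms: none
Why: Fluoride cleaves all three Si–O bonds, and the acetic acid buffer keeps the phenols and the carbinol protonated, so that translactonisation onto the benzylic oxygen and quinone-methide-type epimerisation at the carbinol carbon should be suppressed.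

Compound list
1 | vanillin (4-hydroxy-3-methoxybenzaldehyde) | COc1cc(C=O)ccc1O | starting material
2 | 4-[(tert-butyldimethylsilyl)oxy]-3-methoxybenzaldehyde | COc1cc(C=O)ccc1O[Si](C)(C)C(C)(C)C | intermediate
3 | {4-[(tert-butyldimethylsilyl)oxy]-3-methoxyphenyl}methanol | COc1cc(CO)ccc1O[Si](C)(C)C(C)(C)C | intermediate
4 | [4-(bromomethyl)-2-methoxyphenoxy](tert-butyl)dimethylsilane | COc1cc(CBr)ccc1O[Si](C)(C)C(C)(C)C | intermediate
5 | (R)-4-benzyl-1,3-oxazolidin-2-one | O=C1OC[C@@H](Cc2ccccc2)N1 | starting material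
6 | 4-tert-butoxy-4-oxobutanoic acid (mono-tert-butyl succinate) | CC(C)(C)OC(=O)CCC(=O)O | starting material
7 | 4-tert-butoxy-4-oxobutanoic 2,2-dimethylpropanoic anhydride | CC(C)(C)OC(=O)CCC(=O)OC(=O)C(C)(C)C | intermediate
8 | tert-butyl 4-[(4R)-4-benzyl-2-oxo-1,3-oxazolidin-3-yl]-4-oxobutanoate | O=C1OC[C@@H](Cc2ccccc2)N1C(=O)CCC(=O)OC(C)(C)C | intermediate
9 | tert-butyl (3S,4R)-3-[(4R)-4-benzyl-2-oxo-1,3-oxazolidine-3-carbonyl]-4-{4-[(tert-butyldimethylsilyl)oxy]-3-methoxyphenyl}-4-[(trimethylsilyl)oxy]butanoate | O=C1OC[C@@H](Cc2ccccc2)N1C(=O)[C@@H](CC(=O)OC(C)(C)C)[C@@H](O[Si](C)(C)C)c1ccc(O[Si](C)(C)C(C)(C)C)c(OC)c1 | intermediate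
10 | tert-butyl (3S,4R)-3-[(4R)-4-benzyl-2-oxo-1,3-oxazolidine-3-carbonyl]-4-{4-[(tert-butyldimethylsilyl)oxy]-3-methoxyphenyl}-4-hydroxybutanoate | O=C1OC[C@@H](Cc2ccccc2)N1C(=O)[C@@H](CC(=O)OC(C)(C)C)[C@@H](O)c1ccc(O[Si](C)(C)C(C)(C)C)c(OC)c1 | intermediate
11 | tert-butyl (3S,4R)-3-[(4R)-4-benzyl-2-oxo-1,3-oxazolidine-3-carbonyl]-4-[(tert-butyldimethylsilyl)oxy]-4-{4-[(tert-butyldimethylsilyl)oxy]-3-methoxyphenyl}butanoate | O=C1OC[C@@H](Cc2ccccc2)N1C(=O)[C@@H](CC(=O)OC(C)(C)C)[C@@H](O[Si](C)(C)C(C)(C)C)c1ccc(O[Si](C)(C)C(C)(C)C)c(OC)c1 | intermediate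
12 | tert-butyl (3R,4R)-4-[(tert-butyldimethylsilyl)oxy]-4-{4-[(tert-butyldimethylsilyl)oxy]-3-methoxyphenyl}-3-(hydroxymethyl)butanoate | OC[C@@H](CC(=O)OC(C)(C)C)[C@@H](O[Si](C)(C)C(C)(C)C)c1ccc(O[Si](C)(C)C(C)(C)C)c(OC)c1 | intermediate
13 | (4R)-4-[(R)-[(tert-butyldimethylsilyl)oxy]{4-[(tert-butyldimethylsilyl)oxy]-3-methoxyphenyl}methyl]oxolan-2-one | O=C1C[C@H](CO1)[C@@H](O[Si](C)(C)C(C)(C)C)c1ccc(O[Si](C)(C)C(C)(C)C)c(OC)c1 | intermediate
14 | lithium (3R)-3-[(R)-[(tert-butyldimethylsilyl)oxy]{4-[(tert-butyldimethylsilyl)oxy]-3-methoxyphenyl}methyl]-2,3-dihydrofuran-5-olate (lithium enolate of 13) | [Li+].[O-]C1=C[C@H](CO1)[C@@H](O[Si](C)(C)C(C)(C)C)c1ccc(O[Si](C)(C)C(C)(C)C)c(OC)c1 | intermediate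
15 | (3R,4R)-3-({4-[(tert-butyldimethylsilyl)oxy]-3-methoxyphenyl}methyl)-4-[(R)-[(tert-butyldimethylsilyl)oxy]{4-[(tert-butyldimethylsilyl)oxy]-3-methoxyphenyl}methyl]oxolan-2-one | COc1cc(C[C@H]2C(=O)OC[C@@H]2[C@@H](O[Si](C)(C)C(C)(C)C)c2ccc(O[Si](C)(C)C(C)(C)C)c(OC)c2)ccc1O[Si](C)(C)C(C)(C)C | intermediate
16 | (3R,4R)-3-[(4-hydroxy-3-methoxyphenyl)methyl]-4-[(R)-hydroxy(4-hydroxy-3-methoxyphenyl)methyl]oxolan-2-one | COc1cc(C[C@H]2C(=O)OC[C@@H]2[C@@H](O)c2ccc(O)c(OC)c2)ccc1O | target

Total step count: 9. Longest linear sequence: 6 steps (steps 1, 5, 6, 7, 8, 9 from vanillin, or steps 4 to 9 from the oxazolidinone).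

Steps most likely to fail

Step 5. The pendant tert-butyl ester may compete with the imide for magnesium, eroding anti and facial selectivity or stalling turnover, and the electron-rich benzylic aldolate may undergo retro-aldol equilibration. The fallback sets out from 2 and comes back at 12. Aldehyde 2 is homologated with ethyl diazoacetate and catalytic SnCl2 (Roskamp reaction) to ethyl 3-{4-[(tert-butyldimethylsilyl)oxy]-3-methoxyphenyl}-3-oxopropanoate F1. Asymmetric hydrogenation with RuCl2[(S)-BINAP] and H2 in EtOH, the catalyst antipode chosen to deliver the (R)-carbinol, should give ethyl (3R)-3-{4-[(tert-butyldimethylsilyl)oxy]-3-methoxyphenyl}-3-hydroxypropanoate F2. Double deprotonation with LiN(iPr)2 (2.2 equiv, THF, −78 to −20 °C) forms the chelated dilithium alkoxide-enolate F3, which tert-butyl bromoacetate should alkylate anti to the carbinol substituent (Fráter–Seebach alkylation) to give 4-tert-butyl 1-ethyl (2S)-2-[(R)-{4-[(tert-butyldimethylsilyl)oxy]-3-methoxyphenyl}(hydroxy)methyl]butanedioate F4. TBSOTf and 2,6-lutidine give the silyl ether 4-tert-butyl 1-ethyl (2S)-2-[(R)-[(tert-butyldimethylsilyl)oxy]{4-[(tert-butyldimethylsilyl)oxy]-3-methoxyphenyl}methyl]butanedioate F5. LiBH4 in Et2O/MeOH should reduce the ethyl ester in preference to the tert-butyl ester and deliver 12, which is lactonised as in step 7.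

Step 7. The hydride may over-reduce or open the oxazolidinone ring at the hindered imide, and during the acid-catalysed lactonisation the benzylic silyl ether may ionise or the tert-butyl ester may transesterify too slowly. The fallback sets out from 11 and comes back at 13. LiAlH4 in THF at 0 °C reduces both the imide and the tert-butyl ester to (2R)-2-[(R)-[(tert-butyldimethylsilyl)oxy]{4-[(tert-butyldimethylsilyl)oxy]-3-methoxyphenyl}methyl]butane-1,4-diol F6. Catalytic TEMPO with PhI(OAc)2 in CH2Cl2 then oxidises the less hindered primary alcohol (C4 of the diol, remote from the branch). The resulting hydroxy aldehyde closes to the lactol (4R)-4-[(R)-[(tert-butyldimethylsilyl)oxy]{4-[(tert-butyldimethylsilyl)oxy]-3-methoxyphenyl}methyl]oxolan-2-ol F7, which is oxidised further in the same flask to 13 under neutral conditions.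

Step 8. Alkylation of the hindered enolate may be slow, so that the ionisation-prone bromide decomposes or a second alkylation competes. The fallback sets out from 13 (through enolate 14) and comes back at 15. Enolate 14 is added to aldehyde 2 at −78 °C to give the aldol adduct (4R)-3-[{4-[(tert-butyldimethylsilyl)oxy]-3-methoxyphenyl}(hydroxy)methyl]-4-[(R)-[(tert-butyldimethylsilyl)oxy]{4-[(tert-butyldimethylsilyl)oxy]-3-methoxyphenyl}methyl]oxolan-2-one F8 as a mixture at C3 and the new carbinol carbon. MsCl and Et3N convert it into the methanesulfonate of that adduct F9, which DBU eliminates in the same flask to (3E,4R)-3-({4-[(tert-butyldimethylsilyl)oxy]-3-methoxyphenyl}methylidene)-4-[(R)-[(tert-butyldimethylsilyl)oxy]{4-[(tert-butyldimethylsilyl)oxy]-3-methoxyphenyl}methyl]oxolan-2-one F10. Conjugate reduction with NiCl2·6H2O and NaBH4 in MeOH/THF at 0 °C should give mainly the (3S,4R)-cis epimer of 15 F11, by protonation anti to the C4 substituent. DBU in toluene at 80 °C then equilibrates C3 to the more stable 3,4-trans lactone 15.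

Further compounds
F1 | step 5 | ethyl 3-{4-[(tert-butyldimethylsilyl)oxy]-3-methoxyphenyl}-3-oxopropanoate | CCOC(=O)CC(=O)c1ccc(O[Si](C)(C)C(C)(C)C)c(OC)c1
F2 | step 5 | ethyl (3R)-3-{4-[(tert-butyldimethylsilyl)oxy]-3-methoxyphenyl}-3-hydroxypropanoate | CCOC(=O)C[C@@H](O)c1ccc(O[Si](C)(C)C(C)(C)C)c(OC)c1
F3 | step 5 | dilithium alkoxide-enolate of F2 | [Li+].[Li+].CCOC([O-])=C[C@@H]([O-])c1ccc(O[Si](C)(C)C(C)(C)C)c(OC)c1
F4 | step 5 | 4-tert-butyl 1-ethyl (2S)-2-[(R)-{4-[(tert-butyldimethylsilyl)oxy]-3-methoxyphenyl}(hydroxy)methyl]butanedioate | CCOC(=O)[C@@H](CC(=O)OC(C)(C)C)[C@@H](O)c1ccc(O[Si](C)(C)C(C)(C)C)c(OC)c1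
F5 | step 5 | 4-tert-butyl 1-ethyl (2S)-2-[(R)-[(tert-butyldimethylsilyl)oxy]{4-[(tert-butyldimethylsilyl)oxy]-3-methoxyphenyl}methyl]butanedioate | CCOC(=O)[C@@H](CC(=O)OC(C)(C)C)[C@@H](O[Si](C)(C)C(C)(C)C)c1ccc(O[Si](C)(C)C(C)(C)C)c(OC)c1
F6 | step 7 | (2R)-2-[(R)-[(tert-butyldimethylsilyl)oxy]{4-[(tert-butyldimethylsilyl)oxy]-3-methoxyphenyl}methyl]butane-1,4-diol | OCC[C@H](CO)[C@@H](O[Si](C)(C)C(C)(C)C)c1ccc(O[Si](C)(C)C(C)(C)C)c(OC)c1
F7 | step 7 | (4R)-4-[(R)-[(tert-butyldimethylsilyl)oxy]{4-[(tert-butyldimethylsilyl)oxy]-3-methoxyphenyl}methyl]oxolan-2-ol (anomeric mixture) | OC1C[C@H](CO1)[C@@H](O[Si](C)(C)C(C)(C)C)c1ccc(O[Si](C)(C)C(C)(C)C)c(OC)c1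
F8 | step 8 | (4R)-3-[{4-[(tert-butyldimethylsilyl)oxy]-3-methoxyphenyl}(hydroxy)methyl]-4-[(R)-[(tert-butyldimethylsilyl)oxy]{4-[(tert-butyldimethylsilyl)oxy]-3-methoxyphenyl}methyl]oxolan-2-one (mixture at C3 and the new carbinol carbon) | O=C1OC[C@H]([C@@H](O[Si](C)(C)C(C)(C)C)c2ccc(O[Si](C)(C)C(C)(C)C)c(OC)c2)C1C(O)c1ccc(O[Si](C)(C)C(C)(C)C)c(OC)c1
F9 | step 8 | methanesulfonate of F8 | O=C1OC[C@H]([C@@H](O[Si](C)(C)C(C)(C)C)c2ccc(O[Si](C)(C)C(C)(C)C)c(OC)c2)C1C(OS(C)(=O)=O)c1ccc(O[Si](C)(C)C(C)(C)C)c(OC)c1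
F10 | step 8 | (3E,4R)-3-({4-[(tert-butyldimethylsilyl)oxy]-3-methoxyphenyl}methylidene)-4-[(R)-[(tert-butyldimethylsilyl)oxy]{4-[(tert-butyldimethylsilyl)oxy]-3-methoxyphenyl}methyl]oxolan-2-one | O=C1OC[C@H]([C@@H](O[Si](C)(C)C(C)(C)C)c2ccc(O[Si](C)(C)C(C)(C)C)c(OC)c2)/C1=C\c1ccc(O[Si](C)(C)C(C)(C)C)c(OC)c1
F11 | step 8 | (3S,4R)-3-({4-[(tert-butyldimethylsilyl)oxy]-3-methoxyphenyl}methyl)-4-[(R)-[(tert-butyldimethylsilyl)oxy]{4-[(tert-butyldimethylsilyl)oxy]-3-methoxyphenyl}methyl]oxolan-2-one (cis epimer of 15) | COc1cc(C[C@@H]2C(=O)OC[C@@H]2[C@@H](O[Si](C)(C)C(C)(C)C)c2ccc(O[Si](C)(C)C(C)(C)C)c(OC)c2)ccc1O[Si](C)(C)C(C)(C)C
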